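**Retrosynthetic overview**
1. Target ⇒ the spiro triketone hydroperoxide without its two prenyl groups; double C‑prenylation of the only enolisable ring carbon comes last.
2. Spiro triketone hydroperoxide ⇒ an aromatic 3‑(cyclopentylmethyl)‑2,4,6‑trihydroxyacetophenone. One dearomative oxidative radical ipso‑cyclisation (6‑endo onto the isopropenyl group, O2 capture) makes the spiro carbon, the cyclohexane ring and the tertiary hydroperoxide.
3. Aryl–CH2 bond ⇒ 2,4,6‑trihydroxyacetophenone + a β‑hydroxy aldehyde (reductive alkylation).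
4. Cyclopentanol ⇒ intramolecular aldol of the keto aldehyde from cleavage of (R)‑limonene oxide.
5. Ring order: cyclopentane (aldol) → cyclohexane of the trans‑hydrindane together with the spiro junction (key step); the trione ring is the former arene.

Assumption: the β‑triketone is drawn in the enol form of the given SMILES, and commercial (+)‑limonene 1,2‑oxide (4R, cis/trans mixture) is used as sold.

**Step 1**
Reactants: 1 (+)-limonene 1,2-oxide (4R, cis/trans mixture)
Product: 3 (3R)-6-oxo-3-(prop-1-en-2-yl)heptanal, via (4R)-limonene-1,2-diol 2 (not isolated)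
Conditions: H5IO6 (1.1 equiv), THF/H2O 2:1, 0 °C to rt, 2 h
Reagents that add atoms: water, O
Why: Hydrolysis of either epoxide diastereomer to the diol and Malaprade glycol cleavage give the keto aldehyde; the limonene stereocenter is untouched and becomes C3 (R) of 3.

**Step 2**
Reactants: 3 (3R)-6-oxo-3-(prop-1-en-2-yl)heptanal
Product: 4 (1S,2R,5R)-2-hydroxy-2-methyl-5-(prop-1-en-2-yl)cyclopentane-1-carbaldehyde
Conditions: L-proline (30 mol %), DMSO, rt, 24 h; crude product used directly
Reagents that add atoms: none
Why: Proline-catalysed 5-enolexo enamine aldol addition: the aldehyde enamine adds to the methyl ketone through a hydrogen-bonded transition state that puts the new hydroxyl cis to the formyl group, and the formyl group ends up trans to the isopropenyl group of the existing stereocenter, so C1 (S) and C2 (R) are set by substrate control expected to be matched with L-proline, giving what should be the most stable isomer (methyl, formyl and isopropenyl alternate around the ring).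

**Step 3**
Reactants: 4 (1S,2R,5R)-2-hydroxy-2-methyl-5-(prop-1-en-2-yl)cyclopentane-1-carbaldehyde; 5 2,4,6-trihydroxyacetophenone
Product: 7 1-[2,4,6-trihydroxy-3-{[(1S,2R,5R)-2-hydroxy-2-methyl-5-(prop-1-en-2-yl)cyclopentyl]methyl}phenyl]ethan-1-one, via ortho-quinone methide 6 (not isolated)
Conditions: 5 (3 equiv), Hantzsch ester (1.3 equiv), L-proline (20 mol %), EtOH/CH2Cl2 1:1, rt, 12 h
Reagents that add atoms: 2,4,6-trihydroxyacetophenone (5), CC(=O)c1c(O)cc(O)cc1O
Why: Three-component reductive alkylation: amine-mediated Knoevenagel–Mannich condensation at the nucleophilic ring carbon gives ortho-quinone methide 6, which the Hantzsch ester reduces by conjugate hydride transfer before a second arene can add; no stereocenter is formed and the neutral conditions spare the tertiary aldol.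

**Step 4**
Reactants: 7 1-[2,4,6-trihydroxy-3-{[(1S,2R,5R)-2-hydroxy-2-methyl-5-(prop-1-en-2-yl)cyclopentyl]methyl}phenyl]ethan-1-one
Product: 8 (1R,3'R,3a'S,7'R,7a'R)-3-acetyl-7'-hydroperoxy-3',4-dihydroxy-3',7'-dimethyl-1',2',3',3a',4',6',7',7a'-octahydrospiro[cyclohex-3-ene-1,5'-indene]-2,6-dione
Conditions: Mn(OAc)3·2H2O (20 mol %), AcOH, air (1 atm), 23 °C, 0.01 M, stopped at about 80 % conversion
Reagents that add atoms: dioxygen, O=O
Why: Proposed new method: one-electron oxidation of the electron-rich phloroglucinol by trivalent manganese gives a delocalised radical with spin at the alkylated ring carbon, which closes 6-endo-trig onto the CH2 terminus of the isopropenyl group through a chair transition state (5-exo would need a trans-fused bicyclo[3.3.0]octane), the tertiary radical is captured by O2 and the peroxyl radical is reduced by divalent manganese, which returns the catalyst; the trans ring fusion follows from the trans side chains of 7, the spiro carbon (R) is expected to form preferentially because the acetyl-flanked, metal-chelated carbonyl arm takes the outer (equatorial) position, and O2 adds opposite the resulting axial C6 carbonyl to give (7'R) with equatorial OOH (moderate selectivity expected, epimers removed by chromatography); closest known reaction types are the Mn(OAc)3/O2 hydroperoxidative radical addition of 1,3-dicarbonyls to 1,1-disubstituted alkenes and oxidative radical cyclisations of dearomatised acylphloroglucinols.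

**Step 5**
Reactants: 8 spiro triketone hydroperoxide (as above); 9 prenyl bromide (1-bromo-3-methylbut-2-ene)
Product: 11 (1R,3'R,3a'S,7'R,7a'R)-3-acetyl-7'-hydroperoxy-3',4-dihydroxy-3',7'-dimethyl-5,5-bis(3-methylbut-2-en-1-yl)-1',2',3',3a',4',6',7',7a'-octahydrospiro[cyclohex-3-ene-1,5'-indene]-2,6-dione (CNP0149131.2), via monoprenyl triketone 10 (not isolated)
Conditions: 9 (3 equiv), Na2CO3 (3 equiv), H2O/MeOH 1:1, 0 °C to rt; then 1 M HCl
Reagents that add atoms: prenyl bromide (9), CC(C)=CCBr
Why: Double C-allylation of a cyclic 1,3-dicarbonyl (vinylogous acid) enolate at the only enolisable ring carbon: carbonate (conjugate acid pKa about 10) ionises the triketone (pKa about 5) but not the tertiary hydroperoxide (pKa about 13), and the protic medium favours C- over O-alkylation; no stereocenter is formed and none can epimerise.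

**Compound list**
1 | (+)-limonene 1,2-oxide, (4R), cis/trans mixture | CC(=C)[C@@H]1CCC2(C)OC2C1 | starting material
2 | (4R)-limonene-1,2-diol (C1/C2 configuration irrelevant, both centres are destroyed) | CC(=C)[C@@H]1CCC(C)(O)C(O)C1 | intermediate
3 | (3R)-6-oxo-3-(prop-1-en-2-yl)heptanal | O=CC[C@H](C(C)=C)CCC(C)=O | intermediate
4 | (1S,2R,5R)-2-hydroxy-2-methyl-5-(prop-1-en-2-yl)cyclopentane-1-carbaldehyde (OH cis to CHO; CHO trans to isopropenyl) | O=C[C@H]1[C@@H](CC[C@@]1(C)O)C(C)=C | intermediate
5 | 2,4,6-trihydroxyacetophenone | CC(=O)c1c(O)cc(O)cc1O | starting material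
6 | ortho-quinone methide (Knoevenagel adduct of 4 and 5, alkene geometry undefined) | CC(=O)C1=C(O)C=C(O)C(=C[C@H]2[C@@H](CC[C@@]2(C)O)C(C)=C)C1=O | intermediate
7 | 1-[2,4,6-trihydroxy-3-{[(1S,2R,5R)-2-hydroxy-2-methyl-5-(prop-1-en-2-yl)cyclopentyl]methyl}phenyl]ethan-1-one | CC(=O)c1c(O)cc(O)c(C[C@H]2[C@@H](CC[C@@]2(C)O)C(C)=C)c1O | intermediate
8 | (1R,3'R,3a'S,7'R,7a'R)-3-acetyl-7'-hydroperoxy-3',4-dihydroxy-3',7'-dimethyl-octahydrospiro[cyclohex-3-ene-1,5'-indene]-2,6-dione (trans-hydrindane; C6 carbonyl axial and syn to the axial 7'-methyl; OOH equatorial) | CC(=O)C1=C(O)CC(=O)[C@]2(C[C@H]3[C@@H](CC[C@@]3(C)O)[C@](C)(OO)C2)C1=O | intermediate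
9 | prenyl bromide (1-bromo-3-methylbut-2-ene) | CC(C)=CCBr | starting material
10 | monoprenyl triketone (5-(3-methylbut-2-en-1-yl) derivative of 8, C5 enolisable) | CC(=O)C1=C(O)C(CC=C(C)C)C(=O)[C@]2(C[C@H]3[C@@H](CC[C@@]3(C)O)[C@](C)(OO)C2)C1=O | intermediate
11 | (1R,3'R,3a'S,7'R,7a'R)-3-acetyl-7'-hydroperoxy-3',4-dihydroxy-3',7'-dimethyl-5,5-bis(3-methylbut-2-en-1-yl)-octahydrospiro[cyclohex-3-ene-1,5'-indene]-2,6-dione | CC(=O)C1=C(O)C(CC=C(C)C)(CC=C(C)C)C(=O)[C@]2(C[C@H]3[C@@H](CC[C@@]3(C)O)[C@](C)(OO)C2)C1=O | target

**Step count**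
Total steps: 5. Longest linear sequence: 5 (1 → 3 → 4 → 7 → 8 → 11).

**Steps most likely to fail, with fallbacks**

Step 4 (dearomative spirocyclisation with O2 capture). Three things can go wrong: the aryl radical may not add to the alkene, the product 8 still has an oxidisable CH2 between two carbonyls, and the preference at the spiro carbon may be small. The fallback sets out from 7 and inverts the order. 7 is first dearomatised by double C‑prenylation with 9 (NaOMe, MeOH, 0 °C) at its free ring carbon to give the lupulone-type triketone 4-acetyl-3,5-dihydroxy-2-{[(1S,2R,5R)-2-hydroxy-2-methyl-5-(prop-1-en-2-yl)cyclopentyl]methyl}-6,6-bis(3-methylbut-2-en-1-yl)cyclohexa-2,4-dien-1-one F3. Its enolised triketone is a conventional substrate for Mn(OAc)3·2H2O (cat.)/AcOH/air; the same 6‑endo closure and O2 capture then give a product with no enolisable ring CH left. In F3 the metal is chelated by the acetyl/enol unit next to the reacting carbon, which should reinforce the preference for the required spiro configuration. The known competitor is 5‑exo attack on a geminal prenyl group. This fallback comes back to the route at 11 and replaces steps 4 and 5.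

Step 2 (diastereoselective aldol without dehydration). If proline gives the wrong carbinol epimer or the enal, the fallback sets out from 3. Aldol condensation (piperidine, AcOH, toluene, reflux) gives the enal (5S)-2-methyl-5-(prop-1-en-2-yl)cyclopent-1-ene-1-carbaldehyde F1. Weitz–Scheffer epoxidation (H2O2, NaOH, MeOH, 0 °C) occurs anti to the isopropenyl group and gives the epoxy aldehyde 5-methyl-2-(prop-1-en-2-yl)-6-oxabicyclo[3.1.0]hexane-1-carbaldehyde F2 (oxirane oxygen trans to isopropenyl). Reductive cleavage of the α C–O bond with Na[PhSeB(OEt)3] (from PhSeSePh and NaBH4, EtOH, AcOH, 0 °C), followed by thermodynamic protonation at the α-carbon, then gives the β-hydroxy aldehyde. Here the carbinol configuration is fixed by the epoxidation face, not by the aldol transition state. This fallback comes back to the route at 4.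

Step 5 (double prenylation beside a free hydroperoxide). If O‑alkylation of the hydroperoxide or low conversion at the hindered carbon is seen, the fallback sets out from 8. The hydroperoxide is masked with 2-methoxypropene (PPTS cat., CH2Cl2, 0 °C) as the 2-methoxyprop-2-yl peroxyketal of 8 F4. F4 is then prenylated twice with 9 under strongly basic conditions (NaOMe, MeOH, 0 °C to rt) to give the 2-methoxyprop-2-yl peroxyketal of 11 F5. Mild acid (AcOH/THF/H2O, rt) releases the hydroperoxide. This fallback comes back to the route at 11.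

**Further compounds**
F1 | step 2 | (5S)-2-methyl-5-(prop-1-en-2-yl)cyclopent-1-ene-1-carbaldehyde | O=CC1=C(C)CC[C@H]1C(C)=C
F2 | step 2 | 5-methyl-2-(prop-1-en-2-yl)-6-oxabicyclo[3.1.0]hexane-1-carbaldehyde, oxirane oxygen trans to isopropenyl | O=C[C@@]12O[C@]1(C)CC[C@H]2C(C)=C
F3 | step 4 | 4-acetyl-3,5-dihydroxy-2-{[(1S,2R,5R)-2-hydroxy-2-methyl-5-(prop-1-en-2-yl)cyclopentyl]methyl}-6,6-bis(3-methylbut-2-en-1-yl)cyclohexa-2,4-dien-1-one | CC(=O)C1=C(O)C(CC=C(C)C)(CC=C(C)C)C(=O)C(C[C@H]2[C@@H](CC[C@@]2(C)O)C(C)=C)=C1O
F4 | step 5 | 2-methoxyprop-2-yl peroxyketal of 8 | CC(=O)C1=C(O)CC(=O)[C@]2(C[C@H]3[C@@H](CC[C@@]3(C)O)[C@](C)(OOC(C)(C)OC)C2)C1=O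
F5 | step 5 | 2-methoxyprop-2-yl peroxyketal of 11 | CC(=O)C1=C(O)C(CC=C(C)C)(CC=C(C)C)C(=O)[C@]2(C[C@H]3[C@@H](CC[C@@]3(C)O)[C@](C)(OOC(C)(C)OC)C2)C1=O
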